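(Readings and results were computed for substances that don't exist, noise included.)

If the protic impurity were to cost this flask half of its starting material, its charge would have to be at least 25.0 mM, supposing that one molecule of it takes one molecule of starting material, and this flask holds 1.00 mM, short by a factor of 25.0.

- green: starting material 0.050 M; protic impurity 1.5 mM; run made earlier
- flask: starting material 0.050 M; protic impurity 1.00 mM; time 4.0 min

- green (time / s: target / %, crystals / %): 10.0: 3.8, 0; 15.0: 6.8, 0; 20.0: 10.1, 0; 25.0: 13.0, 2.7

(scatter of a reading: 0.3 percentage points)

- amounts and yields of target count crystals too
- given per volume of solution although it is solid: crystals
- no earlier run changes the charge of protic impurity; that part of a forecast is a guess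

* how much target and crystals together there is at 4.0 min, in percent of the starting material charged
* concentration of target in solution at 4.0 min, in percent of saturation

I follow one molecule of starting material to its first fork, where under that supposition the impurity is the limiting reagent of the side step, because its charge is the smaller. The molecule's chance of being lost there has a ceiling:

toll = 2.00%

The toll, the protic impurity charged over the starting material charged, falls by 1 percentage point from the green run to this flask. I therefore expect at most 2.00% of quenched substrate here.

The forecast gives 85% (72% to 98%) of target and crystals together and a solution at 102% (99% to 115%) of saturation, and it says “Any impurity effect on rate is a guess”.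

    starting material → intermediate (k = 0.0257 s⁻¹)
    intermediate ⇌ target (K = 1.33, k = 0.0496 s⁻¹)
    intermediate ⇌ isomer of the product (K = 2.74, k = 0.0152 s⁻¹)
    crystals ⇌ target, rate k4*(cs4 - [target]) while solid is left; crystals form when [target] > cs4 (solubility = 3.80 mM, k = 0.147 s⁻¹)
    starting material + protic impurity → quenched substrate (k = 8.64 M⁻¹ s⁻¹)
    target → over-reaction product (k = 0.0189 s⁻¹)

The flask gives 34.7% of target and crystals together and a solution at 91.6% of saturation. At 4.00 min it holds 2.00% of quenched substrate, which matches the toll, with 0% of the protic impurity left, and it holds more over-reaction product, 36.7%. A neighbouring flask, the same but charged with 4.00 mM of protic impurity, has a toll of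

8.00%

At 4.00 min that neighbouring flask holds 8.00% of quenched substrate, 36.1% of over-reaction product and 30.2% of target and crystals together.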